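## The problem

Target 16 is a depside. (E)-Caffeic acid (ring A) is esterified with the secondary hydroxyl of an (R)-3-aryl-lactic acid (C1' carboxyl, C2' stereocenter, C3' methylene). The aryl group, ring B, also carries a 4-hydroxybenzyl group (C7 methylene, ring C).

Ring B is 1,2,4,5-tetrasubstituted: C1 bears C3', the neighbouring C2 bears C7, and C4 and C5 bear hydroxyls. Two different carbon chains must therefore sit ortho to each other, each para to one oxygen. Electrophilic substitution on a catechol does not deliver this cleanly.

C2' (R) is the only stereocenter, so no other center can control it. It must come from the chiral pool or a catalyst, and it must not epimerise once it carries an acyloxy group next to a carboxyl derivative.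

The sensitive groups are:
- the two catechols (oxidation in base and air);
- the cinnamate C=C (hydrogenation, conjugate addition);
- the depside ester (cleavage by base);
- the electron-rich diarylmethane (loss of the hydroxybenzyl group in strong acid).

The feature that the plan uses is the substitution pattern of ring B. The two carbon substituents are on the adjacent atoms C1 and C2 and the two oxygens are on C4 and C5. A mirror plane through the midpoints of C1–C2 and C4–C5 therefore relates C1 to C2. Both substituents start with a CH2 on the ring, and C2' is one atom beyond the ring-bound C3'.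

A 4,5-dioxygenated benzyne (C1≡C2) is therefore symmetrical. It can take a benzyl nucleophile at one end and a three-carbon electrophile at the other with no regiochemical question, and that electrophile can be an epoxide that already holds C2'.

## Retrosynthesis

**16 to 13 and 14.** The cut is the Cα=Cβ double bond of the caffeoyl unit, leading back to aldehyde 14 and the malonic half ester 13, with 15 as the condensation intermediate. The neighbouring cut, at the depside acyl–O bond, would bring in ring A as a protected cinnamic acid. Five phenols and one carboxyl would then have to be unmasked in the presence of the C=C bond and the depside ester. Making the alkene last, from unprotected partners, lets everything before it carry benzyl groups that leave by hydrogenolysis. The forward reaction must give the E alkene, tolerate free phenols and acids, and leave C2' alone.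

**13 to 12, then 10 and 11.** Four O–benzyl bonds are cut (12), then the acyl–O bond between the C2' oxygen and the malonyl carbonyl, giving hydroxy ester 10 and Meldrum's acid 11. Compound 11 is a neutral malonyl donor that needs no coupling agent and breaks no bond at C2'. Precursor 10 has lost the whole acyl half. The forward step must acylate a hindered secondary α-hydroxy ester without epimerisation.

**10 to 9.** The ester alkyl group is exchanged, benzyl back to methyl. The only reason is that the chiral three-carbon block 5 is sold as the methyl ester. A benzyl ester lets the acid be freed together with the phenols in the hydrogenolysis to 13. The forward step must be a neutral ester exchange.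

**9 to 2, 4 and 5 (key disconnection).** Both ring-to-CH2 bonds of ring B are cut together, C2–C7 and C1–C3'. This leads to aryne 7, benzylic Grignard reagent 4 and epoxide 5. Cutting only one of these bonds would leave an ortho-functionalised, unsymmetrical arene that itself takes several steps to make. Cutting both uses the symmetry of 7 and reduces ring B to the symmetrical dibromide 2. The precursors are far simpler than 9: 2 is achiral and symmetrical, 4 is a one-ring reagent, and 5 carries C1', C2' and C3' with the configuration already set. The forward reaction must: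
- generate 7 from 2 through the mono-Grignard 6;
- let 4, and not 6 or the product Grignard 8, add to 7;
- make 8 open 5 at C3 and not attack its ester.

**2 to 1, and 4 to 3.** Dibromide 2 comes from 4,5-dibromocatechol 1 by double O-benzylation. Grignard reagent 4 comes from the benzylic chloride 3. Both are one-step preparations from catalogue compounds.

## Roads not taken

**Alternative 1:** The most obvious route is a biomimetic Friedel–Crafts reaction. The cut is the C2–C7 bond of 16. Rosmarinic acid A1 would be hydroxybenzylated by 4-hydroxybenzyl alcohol A2 under acid catalysis, through the para-quinone methide A3, to give 16 in one step.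
- The electrophile has no reason to choose C2 of ring B. Ring B of A1 offers three free positions and ring A three more.
- The product is more electron-rich than A1 and would react again, and A3 would oligomerise with A2.
- The outcome would be a mixture of regioisomers and polybenzylated depsides with near-identical polarity.
- The chosen plan fixes both positions by construction, since the aryne has only two reactive carbons.

**Alternative 2:** The classical linear route makes the C2–C7 bond by cross-coupling and sets C2' by asymmetric reduction.
- 4,5-Bis(benzyloxy)-2-bromobenzaldehyde A4 would undergo Negishi coupling with 4-(benzyloxy)benzylzinc chloride A5 (from 3 by zinc insertion) to give aldehyde A6.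
- Two-carbon homologation by the Erlenmeyer–Plöchl sequence and hydrolysis would give the arylpyruvic acid A7.
- Enantioselective ketone reduction and esterification would then reach the stage of 9.
- This takes five to six steps for what step 3 does in one. The two ortho substituents are introduced one at a time on an arene that must first be differentiated. The configuration of C2' depends on the selectivity of a catalyst on a hindered, enolisable keto acid, whereas 5 supplies it ready-made.

**Alternative 3:** A Catellani-type reaction would also build both ortho bonds in one operation. 1,2-Bis(benzyloxy)-4-iodobenzene A8 would be ortho-benzylated with 3 and terminated at the ipso carbon by a Heck reaction with an acrylate ester, giving cinnamate A9. Sharpless dihydroxylation and removal of the benzylic hydroxyl would follow.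
- A8 has two free positions ortho to iodine. Without an ortho blocking group the palladacycle chemistry alkylates both, giving the wrong 1,2,3-pattern.
- C2' would still need two further steps and a benzylic deoxygenation next to electron-rich rings.
- The aryne reaches the same two neighbouring atoms with no directing or blocking group, and takes the stereocenter in with the electrophile.

Key step: step 3

Remark: the stereodescriptor read from the SMILES is R at C2' (as in natural rosmarinic acid) and the alkene is E. All starting materials (1, 3, 5, 11, 14) are taken as catalogue compounds.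

## Steps

Step 1
Reactants: 1 4,5-dibromobenzene-1,2-diol (4,5-dibromocatechol)
Product: 2 1,2-bis(benzyloxy)-4,5-dibromobenzene
Conditions: BnBr (2.3 equiv), K2CO3, DMF, 60 °C
Reagents that add atoms: benzyl bromide, BrCc1ccccc1
Why: Williamson etherification of both phenols. Benzyl ethers are inert to Grignard reagents and later leave by hydrogenolysis, and the two bromines remain for aryne formation.

Step 2
Reactants: 3 1-(benzyloxy)-4-(chloromethyl)benzene (4-(benzyloxy)benzyl chloride)
Product: 4 4-(benzyloxy)benzylmagnesium chloride (THF solution, titrated)
Conditions: Mg turnings (I2-activated, excess), THF, 0 to 20 °C, slow addition at high dilution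
Reagents that add atoms: magnesium, [Mg]
Why: Direct magnesium insertion into a benzylic chloride. Slow addition and low concentration should suppress Wurtz homocoupling, and the aryl benzyl ether is inert.

Step 3
Reactants: 2 1,2-bis(benzyloxy)-4,5-dibromobenzene; 4 4-(benzyloxy)benzylmagnesium chloride; 5 methyl (2R)-oxirane-2-carboxylate (methyl (R)-glycidate)
Product: 9 methyl (2R)-3-{4,5-bis(benzyloxy)-2-[4-(benzyloxy)benzyl]phenyl}-2-hydroxypropanoate, via bromoarylmagnesium chloride 6 (not isolated), via symmetrical aryne 7 (not isolated), via benzylated arylmagnesium chloride 8 (not isolated)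
Conditions: iPrMgCl·LiCl (1.05 equiv), THF, −15 °C; then 4 (1.5 equiv), −15 to 40 °C; then CuI (10 mol%), 5 (2.0 equiv), −40 to −10 °C; aq. NH4Cl
Reagents that add atoms: none
Why: Br/Mg exchange converts 2 into 6, which is stable at −15 °C and on warming loses MgBrCl to give aryne 7; the benzylic Grignard 4 adds across the strained C1≡C2 bond (carbomagnesiation) to give the ortho-benzylated aryl Grignard 8, and catalytic CuI then turns 8 into an arylcopper species that opens epoxide 5 by SN2 attack at its unsubstituted C3. The closest known reaction types are the addition of Grignard reagents to arynes generated from 2-haloarylmagnesium halides with trapping of the new arylmagnesium by an electrophile, and the copper-catalysed opening of glycidic esters by aryl Grignard reagents to 3-aryl-2-hydroxy esters. No ring is closed; the step forms the two C–C bonds C2–C7 and C1–C3' on neighbouring ring atoms. No stereocenter is created: C2' is brought in by 5, none of its four bonds is touched, and because the CIP order O > CO2Me > CH2 > H is the same in 5 and 9 the descriptor stays R. Regioselectivity on the aryne does not arise, because 7 has a mirror plane through the midpoints of C1≡C2 and C4–C5 and both ends give the same product. Chemoselectivity for the aryne is needed between 4 and the aryl Grignards 6 and 8; the excess and the higher nucleophilicity of the unhindered benzylic reagent should secure it. Site selectivity on 5 (C3 against C2 and against the ester carbonyl) rests on the soft organocopper nucleophile at low temperature and on C3 being the only unsubstituted epoxide carbon. The surplus of 4 is consumed by the excess of 5 and should give a small hydroxy ester that is removed by chromatography.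

Step 4
Reactants: 9 methyl (2R)-3-{4,5-bis(benzyloxy)-2-[4-(benzyloxy)benzyl]phenyl}-2-hydroxypropanoate
Product: 10 benzyl (2R)-3-{4,5-bis(benzyloxy)-2-[4-(benzyloxy)benzyl]phenyl}-2-hydroxypropanoate
Conditions: BnOH (10 equiv), Ti(OiPr)4 (0.3 equiv), toluene, 90 °C, 4 Å molecular sieves
Reagents that add atoms: benzyl alcohol, OCc1ccccc1
Why: Titanate-mediated transesterification, helped by chelation of the α-hydroxy ester to titanium and driven by excess alcohol and removal of methanol. The neutral conditions should leave C2' untouched, and the benzyl ester lets step 6 free the acid together with the phenols.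

Step 5
Reactants: 10 benzyl (2R)-3-{4,5-bis(benzyloxy)-2-[4-(benzyloxy)benzyl]phenyl}-2-hydroxypropanoate; 11 2,2-dimethyl-1,3-dioxane-4,6-dione (Meldrum's acid)
Product: 12 3-{[(2R)-1-(benzyloxy)-3-{4,5-bis(benzyloxy)-2-[4-(benzyloxy)benzyl]phenyl}-1-oxopropan-2-yl]oxy}-3-oxopropanoic acid
Conditions: 11 (1.3 equiv), toluene, 95 °C; aqueous wash to remove malonic acid
Reagents that add atoms: none
Why: Thermal ring opening of Meldrum's acid by the secondary alcohol, with loss of acetone, gives the malonic half ester without a coupling agent or base. The C2'–O bond is not broken, so the configuration is retained.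

Step 6
Reactants: 12 3-{[(2R)-1-(benzyloxy)-3-{4,5-bis(benzyloxy)-2-[4-(benzyloxy)benzyl]phenyl}-1-oxopropan-2-yl]oxy}-3-oxopropanoic acid
Product: 13 (2R)-2-[(carboxyacetyl)oxy]-3-{4,5-dihydroxy-2-[(4-hydroxyphenyl)methyl]phenyl}propanoic acid
Conditions: H2 (1 atm), Pd/C (10 wt%), THF/EtOAc, 20 °C
Reagents that add atoms: none
Why: Hydrogenolysis of three aryl benzyl ethers and the benzyl ester in one operation. No alkene is present yet, and the diarylmethane, the malonyl ester and C2' are not affected under these conditions.

Step 7
Reactants: 13 (2R)-2-[(carboxyacetyl)oxy]-3-{4,5-dihydroxy-2-[(4-hydroxyphenyl)methyl]phenyl}propanoic acid; 14 3,4-dihydroxybenzaldehyde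
Product: 16 (2R)-2-{[(2E)-3-(3,4-dihydroxyphenyl)prop-2-enoyl]oxy}-3-{4,5-dihydroxy-2-[(4-hydroxyphenyl)methyl]phenyl}propanoic acid (CNP0370714.1), via arylidenemalonic half ester 15 (not isolated)
Conditions: 14 (1.3 equiv), piperidine (0.3 equiv), pyridine, 55 °C, argon; then 1 M HCl, reversed-phase chromatography
Reagents that add atoms: none
Why: Knoevenagel–Doebner condensation: the piperidine-derived iminium of 14 condenses with the malonic half ester to give 15, which decarboxylates in pyridine to the cinnamate with the aryl group trans to the ester (E). The C1' carboxylate formed in the basic medium should protect C2' from enolisation. Compound 15 is drawn with the aryl group trans to the ester carbonyl; the other isomer would give the same product.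

## Compound list

1 | 4,5-dibromobenzene-1,2-diol | Oc1cc(Br)c(Br)cc1O | starting material
2 | 1,2-bis(benzyloxy)-4,5-dibromobenzene | Brc1cc(OCc2ccccc2)c(OCc2ccccc2)cc1Br | intermediate
3 | 1-(benzyloxy)-4-(chloromethyl)benzene | ClCc1ccc(OCc2ccccc2)cc1 | starting material
4 | 4-(benzyloxy)benzylmagnesium chloride | Cl[Mg]Cc1ccc(OCc2ccccc2)cc1 | intermediate
5 | methyl (2R)-oxirane-2-carboxylate | COC(=O)[C@H]1CO1 | starting material
6 | [4,5-bis(benzyloxy)-2-bromophenyl]magnesium chloride | Cl[Mg]c1cc(OCc2ccccc2)c(OCc2ccccc2)cc1Br | intermediate
7 | 4,5-bis(benzyloxy)benzyne (4,5-bis(benzyloxy)-1,2-didehydrobenzene) | C1(OCc2ccccc2)=CC#CC=C1OCc3ccccc3 | intermediate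
8 | {4,5-bis(benzyloxy)-2-[4-(benzyloxy)benzyl]phenyl}magnesium chloride | Cl[Mg]c1cc(OCc2ccccc2)c(OCc2ccccc2)cc1Cc1ccc(OCc2ccccc2)cc1 | intermediate
9 | methyl (2R)-3-{4,5-bis(benzyloxy)-2-[4-(benzyloxy)benzyl]phenyl}-2-hydroxypropanoate | COC(=O)[C@H](O)Cc1cc(OCc2ccccc2)c(OCc2ccccc2)cc1Cc1ccc(OCc2ccccc2)cc1 | intermediate
10 | benzyl (2R)-3-{4,5-bis(benzyloxy)-2-[4-(benzyloxy)benzyl]phenyl}-2-hydroxypropanoate | O=C(OCc1ccccc1)[C@H](O)Cc1cc(OCc2ccccc2)c(OCc2ccccc2)cc1Cc1ccc(OCc2ccccc2)cc1 | intermediate
11 | 2,2-dimethyl-1,3-dioxane-4,6-dione | CC1(C)OC(=O)CC(=O)O1 | starting material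
12 | 3-{[(2R)-1-(benzyloxy)-3-{4,5-bis(benzyloxy)-2-[4-(benzyloxy)benzyl]phenyl}-1-oxopropan-2-yl]oxy}-3-oxopropanoic acid | OC(=O)CC(=O)O[C@H](Cc1cc(OCc2ccccc2)c(OCc2ccccc2)cc1Cc1ccc(OCc2ccccc2)cc1)C(=O)OCc1ccccc1 | intermediate
13 | (2R)-2-[(carboxyacetyl)oxy]-3-{4,5-dihydroxy-2-[(4-hydroxyphenyl)methyl]phenyl}propanoic acid | OC(=O)CC(=O)O[C@H](Cc1cc(O)c(O)cc1Cc1ccc(O)cc1)C(=O)O | intermediate
14 | 3,4-dihydroxybenzaldehyde | O=Cc1ccc(O)c(O)c1 | starting material
15 | (2E)-2-({[(1R)-1-carboxy-2-{4,5-dihydroxy-2-[(4-hydroxyphenyl)methyl]phenyl}ethyl]oxy}carbonyl)-3-(3,4-dihydroxyphenyl)prop-2-enoic acid | OC(=O)/C(=C\c1ccc(O)c(O)c1)C(=O)O[C@H](Cc1cc(O)c(O)cc1Cc1ccc(O)cc1)C(=O)O | intermediate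
16 | (2R)-2-{[(2E)-3-(3,4-dihydroxyphenyl)prop-2-enoyl]oxy}-3-{4,5-dihydroxy-2-[(4-hydroxyphenyl)methyl]phenyl}propanoic acid | O=C(/C=C/c1ccc(O)c(O)c1)O[C@H](Cc1cc(O)c(O)cc1Cc1ccc(O)cc1)C(=O)O | target

## Step count and risks

Total steps: 7. Longest linear sequence: 6 steps (step 1 or step 2, then steps 3 to 7).

**Step 3 (key step).** Several processes could lower the outcome:
- slow loss of MgBrCl from 6, so that the aryne forms only at temperatures where the organomagnesium species begin to decompose;
- capture of 7 by 6 or 8 in place of 4, giving biaryl oligomers;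
- proton transfer from the doubly benzylic C7 methylene to the aryl–magnesium bond of 8 during the warm period, which would quench the nucleophile before the epoxide arrives;
- attack of a Grignard reagent at the ester carbonyl of 5 instead of at C3.

Fallback, stepwise and with known chemistry, setting out from 2 and returning at 8 and thus 9. Compound 6 is made as in step 3 but kept at −15 °C, where it does not eliminate. It is added to commercial 4-(benzyloxy)benzaldehyde to give the racemic carbinol [4,5-bis(benzyloxy)-2-bromophenyl][4-(benzyloxy)phenyl]methanol F1. Ionic reduction (Et3SiH, CF3CO2H, CH2Cl2, 0 °C) removes the hydroxyl and gives 1,2-bis(benzyloxy)-4-[4-(benzyloxy)benzyl]-5-bromobenzene F2. A second Br/Mg exchange (iPrMgCl·LiCl, THF, 0 °C) gives 8 with no aryne and no excess benzylic Grignard. Compound 8 is then treated with CuI and 5 as in step 3 to give 9.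

**Step 7.** Possible failures are:
- decarboxylation of the malonic half ester to an acetate before it condenses;
- aminolysis of the malonyl ester by piperidine;
- air oxidation of the catechols in the basic medium;
- loss of material on isolating a polar polyphenolic acid.

Fallback, setting out from 12 and returning at 16, with the order of olefination and deprotection reversed. Compound 12 is condensed under the same Knoevenagel–Doebner conditions with commercial 3,4-bis(benzyloxy)benzaldehyde, with no free phenol present. This gives benzyl (2R)-2-{[(2E)-3-[3,4-bis(benzyloxy)phenyl]prop-2-enoyl]oxy}-3-{4,5-bis(benzyloxy)-2-[4-(benzyloxy)benzyl]phenyl}propanoate F3. The five aryl benzyl ethers and the benzyl ester are then cleaved without touching the alkene by BCl3 and pentamethylbenzene as cation scavenger (CH2Cl2, −78 to 0 °C), giving 16. Cleavage of the benzyl ester under these conditions is the least certain part of this fallback.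

**Step 5.** Possible failures are sluggish acylation of the hindered, electron-poor α-hydroxyl and thermal decarboxylation of the half ester once formed.

Fallback, setting out from 10 and returning at 13. Compound 10 is esterified with commercial monobenzyl malonate (EDC·HCl, DMAP cat., CH2Cl2, 0 °C) to give benzyl (2R)-2-{[3-(benzyloxy)-3-oxopropanoyl]oxy}-3-{4,5-bis(benzyloxy)-2-[4-(benzyloxy)benzyl]phenyl}propanoate F4. Its five benzyl groups are removed under the conditions of step 6, giving 13 directly.

**Step 4.** Possible failures are incomplete ester exchange at equilibrium, partial formation of the isopropyl ester from the titanate ligands, and difficult removal of excess benzyl alcohol.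

Fallback, setting out from 9 and returning at 10. Saponification (LiOH, THF/H2O, 0 °C) gives (2R)-3-{4,5-bis(benzyloxy)-2-[4-(benzyloxy)benzyl]phenyl}-2-hydroxypropanoic acid F5. Selective O-alkylation of the carboxylate (BnBr, KHCO3, DMF, 20 °C) then gives 10.

## Further compounds

F1 | step 3 | [4,5-bis(benzyloxy)-2-bromophenyl][4-(benzyloxy)phenyl]methanol (racemic) | OC(c1ccc(OCc2ccccc2)cc1)c1cc(OCc2ccccc2)c(OCc2ccccc2)cc1Br
F2 | step 3 | 1,2-bis(benzyloxy)-4-[4-(benzyloxy)benzyl]-5-bromobenzene | Brc1cc(OCc2ccccc2)c(OCc2ccccc2)cc1Cc1ccc(OCc2ccccc2)cc1
F3 | step 7 | benzyl (2R)-2-{[(2E)-3-[3,4-bis(benzyloxy)phenyl]prop-2-enoyl]oxy}-3-{4,5-bis(benzyloxy)-2-[4-(benzyloxy)benzyl]phenyl}propanoate | O=C(/C=C/c1ccc(OCc2ccccc2)c(OCc2ccccc2)c1)O[C@H](Cc1cc(OCc2ccccc2)c(OCc2ccccc2)cc1Cc1ccc(OCc2ccccc2)cc1)C(=O)OCc1ccccc1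
F4 | step 5 | benzyl (2R)-2-{[3-(benzyloxy)-3-oxopropanoyl]oxy}-3-{4,5-bis(benzyloxy)-2-[4-(benzyloxy)benzyl]phenyl}propanoate | O=C(CC(=O)OCc1ccccc1)O[C@H](Cc1cc(OCc2ccccc2)c(OCc2ccccc2)cc1Cc1ccc(OCc2ccccc2)cc1)C(=O)OCc1ccccc1
F5 | step 4 | (2R)-3-{4,5-bis(benzyloxy)-2-[4-(benzyloxy)benzyl]phenyl}-2-hydroxypropanoic acid | OC(=O)[C@H](O)Cc1cc(OCc2ccccc2)c(OCc2ccccc2)cc1Cc1ccc(OCc2ccccc2)cc1
A1 | alternative 1 | rosmarinic acid, (2R)-3-(3,4-dihydroxyphenyl)-2-{[(2E)-3-(3,4-dihydroxyphenyl)prop-2-enoyl]oxy}propanoic acid | O=C(/C=C/c1ccc(O)c(O)c1)O[C@H](Cc1ccc(O)c(O)c1)C(=O)O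
A2 | alternative 1 | 4-(hydroxymethyl)phenol (4-hydroxybenzyl alcohol) | OCc1ccc(O)cc1
A3 | alternative 1 | 4-methylidenecyclohexa-2,5-dien-1-one (para-quinone methide) | C=C1C=CC(=O)C=C1
A4 | alternative 2 | 4,5-bis(benzyloxy)-2-bromobenzaldehyde | O=Cc1cc(OCc2ccccc2)c(OCc2ccccc2)cc1Br
A5 | alternative 2 | 4-(benzyloxy)benzylzinc chloride | Cl[Zn]Cc1ccc(OCc2ccccc2)cc1
A6 | alternative 2 | 4,5-bis(benzyloxy)-2-[4-(benzyloxy)benzyl]benzaldehyde | O=Cc1cc(OCc2ccccc2)c(OCc2ccccc2)cc1Cc1ccc(OCc2ccccc2)cc1
A7 | alternative 2 | 3-{4,5-bis(benzyloxy)-2-[4-(benzyloxy)benzyl]phenyl}-2-oxopropanoic acid | OC(=O)C(=O)Cc1cc(OCc2ccccc2)c(OCc2ccccc2)cc1Cc1ccc(OCc2ccccc2)cc1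
A8 | alternative 3 | 1,2-bis(benzyloxy)-4-iodobenzene | Ic1ccc(OCc2ccccc2)c(OCc2ccccc2)c1
A9 | alternative 3 | methyl (2E)-3-{4,5-bis(benzyloxy)-2-[4-(benzyloxy)benzyl]phenyl}prop-2-enoate | COC(=O)/C=C/c1cc(OCc2ccccc2)c(OCc2ccccc2)cc1Cc1ccc(OCc2ccccc2)cc1
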